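**Plan**
- Retrosynthesis: the C14 aldehyde is taken back to a methyl group and the C8 ester to the alcohol. The ring is then cut at C8–C9 with transposition of C1=C10. This is possible because C9 is the CH2 that joins the C8 carbinol to the C1=C10 ring olefin, a homoallylic alcohol inside the ten-membered ring. It gives an open chain with a C8 aldehyde, a C1 boronate and a C9=C10 methylene. Further cuts are C1=C10 (Wittig) and C6–C7 together with the lactone C–O bond.
- Forward: nerol gives the epoxy aldehyde; the lactone ring is made first (C6–C7), the chain is extended at C1, C1 is borylated, and the ten-membered ring is closed last.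
- Stereochemistry: C4/C5 from the Sharpless epoxidation, C6 by Felkin–Anh addition, C7 from the geometry of an allylboronate in a chair. C1 (temporary) comes from a chiral Cu catalyst; C8 and the ring-cis olefin come by transfer from C1.
- The α-methylene lactone is masked as its phenylselenide adduct while the Cu–boryl reagent and the C8 aldehyde are present; C14 is oxidised at the end.

Key step: step 14

Remarks:
- Atom numbers are those of the germacranolide target throughout (C1–C10 ring, C11–C13 lactone arm, C14 on C10, C15 on C4).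
- Assumption: the QuinoxP* enantiomer used with CuCl is taken to be the one that gives the (1R)-boronate from carbonate 17; the sense is checked on a model carbonate.
- Assumption: the selenol adduct of step 10 is drawn as the 7,11-trans isomer; the C11 epimer would serve equally, because C11 returns to sp2 in step 16.

**Route**

Step 1
Reactants: 1 nerol
Product: 2 (2S,3R)-2,3-epoxynerol
Conditions: Ti(O-i-Pr)4 (10 mol %), L-(+)-diethyl tartrate (12 mol %), t-BuOOH, 4 Å MS, CH2Cl2, −20 °C
Reagents that add atoms: tert-butyl hydroperoxide, CC(C)(C)OO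
Why: Sharpless asymmetric epoxidation of the allylic alcohol; the L-(+)-tartrate complex delivers oxygen to one face of the C4=C5 olefin and sets C4 (R) and C5 (S), while the remote olefin has no directing hydroxyl.

Step 2
Reactants: 2 (2S,3R)-2,3-epoxynerol
Product: 3 (2R,3R)-3-methyl-3-(4-methylpent-3-en-1-yl)oxirane-2-carbaldehyde
Conditions: TEMPO (10 mol %), PhI(OAc)2, CH2Cl2, rt; used crude
Reagents that add atoms: none
Why: Oxoammonium (TEMPO) oxidation of a primary epoxy alcohol to the epoxy aldehyde under near-neutral conditions that leave the epoxide and the trisubstituted olefin alone.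

Step 3
Reactants: 4 tert-butyldimethyl(prop-2-yn-1-yloxy)silane
Product: 6 methyl 4-[(tert-butyldimethylsilyl)oxy]but-2-ynoate, via lithium acetylide 5 (not isolated)
Conditions: n-BuLi, THF, −78 °C; then ClCO2Me, −78 → 0 °C
Reagents that add atoms: methyl chloroformate, COC(=O)Cl
Why: Acylation of a lithium acetylide with a chloroformate, a standard route to alk-2-ynoates.

Step 4
Reactants: 6 methyl 4-[(tert-butyldimethylsilyl)oxy]but-2-ynoate
Product: 8 methyl (Z)-4-[(tert-butyldimethylsilyl)oxy]-2-[(4,4,5,5-tetramethyl-1,3,2-dioxaborolan-2-yl)methyl]but-2-enoate, via alkenylalane 7 (not isolated)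
Conditions: DIBAL-H, HMPA, THF, 0 °C; then ICH2Bpin, 0 °C → rt
Reagents that add atoms: 2-(iodomethyl)-4,4,5,5-tetramethyl-1,3,2-dioxaborolane, ICB1OC(C)(C)C(C)(C)O1
Why: Syn hydroalumination of the ynoate places Al on the α-carbon and the silyloxymethyl group cis to the ester; trapping with the iodomethylboronate then gives the ester-substituted allylboronate with CH2OTBS trans to CH2B.

Step 5
Reactants: 3 epoxy aldehyde; 8 ester-substituted allylboronate
Product: 10 trans-6,7-disubstituted α-methylene-γ-butyrolactone (C8 silyl ether; isopropylidene terminus), via O-boryl adduct 9 (not isolated)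
Conditions: toluene, 60 °C; then PPTS (cat.), rt
Reagents that add atoms: none
Why: Allylboration through a chair followed by lactonisation of the borate onto the methyl ester: Felkin–Anh attack anti to the epoxide C–O bond sets C6 (S), and the geometry of 8 (CH2OTBS trans to CH2B) gives the anti adduct, so C7 is set with the C6 and C7 substituents trans on the lactone.

Step 6
Reactants: 10 lactone with isopropylidene terminus
Product: 12 C1 aldehyde, via ozonide 11 (not isolated)
Conditions: O3, CH2Cl2, −78 °C; then Me2S, −78 °C → rt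
Reagents that add atoms: ozone, [O-][O+]=O
Why: Ozonolysis with reductive work-up; the electron-rich trisubstituted olefin reacts far faster than the electron-poor exocyclic methylene of the lactone.

Step 7
Reactants: 12 C1 aldehyde
Product: 13 (E)-2-methyl enal (C1=C10 with CH3 and CHO on C10)
Conditions: Ph3P=C(CH3)CHO, toluene, 80 °C
Reagents that add atoms: 2-(triphenylphosphoranylidene)propanal, CC(C=O)=P(c1ccccc1)(c1ccccc1)c1ccccc1
Why: Wittig olefination with a stabilised formyl ylide, which gives the (E)-trisubstituted enal and does not touch the lactone or the epoxide.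

Step 8
Reactants: 13 enal
Product: 14 allylic alcohol (C9 hydroxyl)
Conditions: NaBH4, CeCl3·7H2O, MeOH, −40 °C
Reagents that add atoms: none
Why: Luche reduction, a fast 1,2-reduction of the aldehyde that should spare the α-methylene lactone at low temperature with a limited amount of hydride.

Step 9
Reactants: 14 allylic alcohol
Product: 15 allylic methyl carbonate
Conditions: ClCO2Me, pyridine, CH2Cl2, 0 °C
Reagents that add atoms: methyl chloroformate, COC(=O)Cl
Why: Acylation of the primary alcohol with a chloroformate installs the leaving group for the copper-catalysed substitution.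

Step 10
Reactants: 15 allylic methyl carbonate
Product: 16 13-phenylselanyl-11,13-dihydro lactone (11S)
Conditions: PhSeH, Et3N (10 mol %), THF, 0 °C
Reagents that add atoms: benzeneselenol, [SeH]c1ccccc1
Why: Seleno-Michael addition to the α-methylene lactone, much faster than epoxide opening or attack on the carbonate; it removes the acceptor that a Cu–boryl species would attack and lowers the acidity of C7–H, and C11 is protonated to the 7,11-trans lactone.

Step 11
Reactants: 16 selenide
Product: 17 C8 primary alcohol
Conditions: HF·pyridine, pyridine, THF, 0 °C → rt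
Reagents that add atoms: none
Why: Buffered fluoride cleavage of the primary silyl ether, compatible with the epoxide, the carbonate and the selenide; it is done before borylation because an allylboronate would not survive fluoride.

Step 12
Reactants: 17 C8 alcohol with allylic carbonate
Product: 18 (1R)-allyl pinacolboronate with C9=C10 methylene
Conditions: CuCl (10 mol %), KO-t-Bu (10 mol %), QuinoxP* (10 mol %, antipode chosen for the 1R configuration), B2pin2 (2 equiv), THF, 0 °C
Reagents that add atoms: bis(pinacolato)diboron, CC1(C)OB(OC1(C)C)B1OC(C)(C)C(C)(C)O1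
Why: Copper-catalysed γ-selective (SN2′) borylation of an allylic carbonate: the ligated Cu–Bpin adds across C1=C10 with boron on C1 and the carbonate leaves from C9 as CO2 and methoxide, the chiral bisphosphine choosing the olefin face and so setting C1 (R).

Step 13
Reactants: 18 (1R)-allylboronate alcohol
Product: 19 C8 aldehyde with C1 pinacolboronate and C9=C10 methylene
Conditions: SO3·pyridine, DMSO, i-Pr2NEt, CH2Cl2, 0 °C; used at once
Reagents that add atoms: none
Why: Parikh–Doering oxidation, an activated-DMSO method that does not oxidise the selenide and is run cold and briefly so that the α-substituted allylboronate does not yet add to the new aldehyde.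

Step 14
Reactants: 19 C8 aldehyde with C1 pinacolboronate
Product: 21 ten-membered 8-hydroxy epoxy lactone with ring-cis C1=C10 olefin, via macrocyclic borate 20 (not isolated)
Conditions: toluene, 0.002 M, rt → 70 °C; then aqueous NaHCO3 work-up
Reagents that add atoms: none
Why: Proposed new method: the aldehyde oxygen binds boron and C9 of the 2-methylallyl unit adds to C8 through a six-membered chair (B, O, C8, C9, C10, C1) while the C1–B bond becomes the C1=C10 π bond, an SE2′ allylboration that needs no promoter and so leaves epoxide, lactone and selenide alone. The closest known reactions are the allylboration of aldehydes by α-substituted allyl pinacolboronates with chirality transfer and intramolecular allylborations that close five- to seven-membered rings; a ten-membered closure is not known. The ring closes in a 10-exo-trig sense at the carbonyl group, the chair being bridged by the six-atom C2–C7 tether, which the cis-epoxide and the lactone already bend. C8 is controlled by the boron-bearing C1 centre: with the pinacol ester and the C10 methyl group, C2 should sit axial (away from the dioxaborolane methyls and free of A(1,2) strain) and C7 equatorial, so (1R) leads to (8R). The same axial C2 ends cis to C9 in the new olefin, so the single C1 epimer secures both the C8 configuration and the ring-cis geometry. Intermolecular addition is the main competing path and is held back by high dilution.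

Step 15
Reactants: 21 macrocyclic 8-alcohol
Product: 22 8-(3-methylbutanoyl) ester
Conditions: (i-BuCO)2O, DMAP (cat.), Et3N, CH2Cl2, 0 °C → rt
Reagents that add atoms: 3-methylbutanoic anhydride, CC(C)CC(=O)OC(=O)CC(C)C
Why: DMAP-catalysed acylation of the secondary alcohol with an anhydride, with retention at C8.

Step 16
Reactants: 22 selenide ester
Product: 24 14-deoxy α-methylene lactone ester, via selenoxide 23 (not isolated)
Conditions: 30% aq. H2O2, pyridine, CH2Cl2, 0 °C → rt
Reagents that add atoms: none
Why: Selenide oxidation and selenoxide syn-elimination at or below room temperature; C11–H is the only β-hydrogen, so the C11=C13 methylene is regenerated.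

Step 17
Reactants: 24 14-deoxy lactone ester
Product: 25 14-hydroxy compound
Conditions: SeO2 (30 mol %), t-BuOOH (3 equiv), CH2Cl2, rt
Reagents that add atoms: tert-butyl hydroperoxide, CC(C)(C)OO (oxygen relayed through selenium dioxide, O=[Se]=O)
Why: SeO2 allylic oxidation (ene reaction, then [2,3] shift): the C10 methyl lies trans to C2, the position this reagent prefers, and C9 is deactivated by the neighbouring acyloxy group; the reagent is known to hydroxylate the C10 methyl of related 4,5-epoxy germacranolides, and any enal formed is already the target.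

Step 18
Reactants: 25 14-hydroxy compound
Product: 26 CNP0260081.1
Conditions: MnO2, CH2Cl2, rt
Reagents that add atoms: none
Why: MnO2 oxidation of a primary allylic alcohol to the enal without change of olefin geometry and without touching the ester, the epoxide or the lactone.

**Compound list**

1 | nerol, (Z)-3,7-dimethylocta-2,6-dien-1-ol | CC(C)=CCC/C(C)=C\CO | starting material
2 | (2S,3R)-2,3-epoxynerol, [(2S,3R)-3-methyl-3-(4-methylpent-3-en-1-yl)oxiran-2-yl]methanol | CC(C)=CCC[C@@]1(C)O[C@H]1CO | intermediate
3 | (2R,3R)-3-methyl-3-(4-methylpent-3-en-1-yl)oxirane-2-carbaldehyde | CC(C)=CCC[C@@]1(C)O[C@H]1C=O | intermediate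
4 | tert-butyldimethyl(prop-2-yn-1-yloxy)silane | C#CCO[Si](C)(C)C(C)(C)C | starting material
5 | lithium acetylide of 4 | [Li]C#CCO[Si](C)(C)C(C)(C)C | intermediate (not isolated)
6 | methyl 4-[(tert-butyldimethylsilyl)oxy]but-2-ynoate | COC(=O)C#CCO[Si](C)(C)C(C)(C)C | intermediate
7 | methyl 2-(diisobutylalumanyl)-4-[(tert-butyldimethylsilyl)oxy]but-2-enoate, silyloxymethyl cis to the ester | COC(=O)/C(=C\CO[Si](C)(C)C(C)(C)C)[Al](CC(C)C)CC(C)C | intermediate (not isolated)
8 | methyl (Z)-4-[(tert-butyldimethylsilyl)oxy]-2-[(4,4,5,5-tetramethyl-1,3,2-dioxaborolan-2-yl)methyl]but-2-enoate (CH2OTBS cis to CO2Me, trans to CH2B) | COC(=O)/C(CB1OC(C)(C)C(C)(C)O1)=C\CO[Si](C)(C)C(C)(C)C | intermediate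
9 | O-pinacolboryl anti adduct: methyl 2-methylene ester with C7 (CH2OTBS) and C6 (OBpin) anti, C6 anti to the (4R,5S)-epoxide | COC(=O)C(=C)[C@H](CO[Si](C)(C)C(C)(C)C)[C@H](OB1OC(C)(C)C(C)(C)O1)[C@@H]2O[C@]2(C)CCC=C(C)C | intermediate (not isolated)
10 | α-methylene-γ-butyrolactone (12,6-olide), C6 (S) bearing the (4R,5S)-epoxide chain ending in CH=CMe2, C7 (R) bearing CH2OTBS, 6,7-trans | C=C1C(=O)O[C@@H]([C@H]1CO[Si](C)(C)C(C)(C)C)[C@@H]1O[C@]1(C)CCC=C(C)C | intermediate
11 | ozonide (1,2,4-trioxolane) of 10 at the isopropylidene olefin | C=C1C(=O)O[C@@H]([C@H]1CO[Si](C)(C)C(C)(C)C)[C@@H]1O[C@]1(C)CCC2OOC(C)(C)O2 | intermediate (not isolated)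
12 | C1 aldehyde of the lactone silyl ether (C4–C7 as in 10) | C=C1C(=O)O[C@@H]([C@H]1CO[Si](C)(C)C(C)(C)C)[C@@H]1O[C@]1(C)CCC=O | intermediate
13 | (E)-enal: C1=C10 with CH3 and CHO on C10, CHO trans to C2 | C=C1C(=O)O[C@@H]([C@H]1CO[Si](C)(C)C(C)(C)C)[C@@H]1O[C@]1(C)CC/C=C(\C)C=O | intermediate
14 | (E)-allylic alcohol (C9 OH) | C=C1C(=O)O[C@@H]([C@H]1CO[Si](C)(C)C(C)(C)C)[C@@H]1O[C@]1(C)CC/C=C(\C)CO | intermediate
15 | (E)-allylic methyl carbonate at C9 | C=C1C(=O)O[C@@H]([C@H]1CO[Si](C)(C)C(C)(C)C)[C@@H]1O[C@]1(C)CC/C=C(\C)COC(=O)OC | intermediate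
16 | 13-(phenylselanyl)-11,13-dihydro lactone, (4R,5S,6S,7R,11S), C8 silyl ether, C9 carbonate | c1ccccc1[Se]C[C@@H]1C(=O)O[C@@H]([C@H]1CO[Si](C)(C)C(C)(C)C)[C@@H]1O[C@]1(C)CC/C=C(\C)COC(=O)OC | intermediate
17 | C8 primary alcohol of 16 | c1ccccc1[Se]C[C@@H]1C(=O)O[C@@H]([C@H]1CO)[C@@H]1O[C@]1(C)CC/C=C(\C)COC(=O)OC | intermediate
18 | (1R)-C1 pinacolboronate with C9=C10 methylene and C10 methyl, C8 alcohol | c1ccccc1[Se]C[C@@H]1C(=O)O[C@@H]([C@H]1CO)[C@@H]1O[C@]1(C)CC[C@@H](B2OC(C)(C)C(C)(C)O2)C(C)=C | intermediate
19 | C8 aldehyde with (1R)-C1 pinacolboronate and C9=C10 methylene (C4–C7, C11 arranged as in 18) | c1ccccc1[Se]C[C@@H]1C(=O)O[C@@H]([C@H]1C=O)[C@@H]1O[C@]1(C)CC[C@@H](B2OC(C)(C)C(C)(C)O2)C(C)=C | intermediate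
20 | macrocyclic 8-O-pinacolborate of 21 | c1ccccc1[Se]C[C@@H]1C(=O)O[C@H]2[C@H]1[C@H](OB3OC(C)(C)C(C)(C)O3)C/C(C)=C\CC[C@@]1(C)O[C@@H]21 | intermediate (not isolated)
21 | (1(10)Z,4R,5S,6S,7R,8R,11S)-4,5-epoxy-8-hydroxy-13-(phenylselanyl)germacr-1(10)-en-12,6-olide (C2 and C9 cis on the olefin) | c1ccccc1[Se]C[C@@H]1C(=O)O[C@H]2[C@H]1[C@H](O)C/C(C)=C\CC[C@@]1(C)O[C@@H]21 | intermediate
22 | 8-O-(3-methylbutanoyl) ester of 21 | c1ccccc1[Se]C[C@@H]1C(=O)O[C@H]2[C@H]1[C@H](OC(=O)CC(C)C)C/C(C)=C\CC[C@@]1(C)O[C@@H]21 | intermediate
23 | selenoxide of 22 (mixture at selenium) | O=[Se](C[C@@H]1C(=O)O[C@H]2[C@H]1[C@H](OC(=O)CC(C)C)C/C(C)=C\CC[C@@]1(C)O[C@@H]21)c1ccccc1 | intermediate (not isolated)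
24 | (1(10)Z,4R,5S,6S,7R,8R)-4,5-epoxy-8-(3-methylbutanoyloxy)germacra-1(10),11(13)-dien-12,6-olide | C=C1C(=O)O[C@H]2[C@H]1[C@H](OC(=O)CC(C)C)C/C(C)=C\CC[C@@]1(C)O[C@@H]21 | intermediate
25 | 14-hydroxy derivative of 24 (olefin geometry unchanged: C2 and C9 cis) | C=C1C(=O)O[C@H]2[C@H]1[C@H](OC(=O)CC(C)C)C/C(CO)=C\CC[C@@]1(C)O[C@@H]21 | intermediate
26 | CNP0260081.1, (4R,5S,6S,7R,8R)-4,5-epoxy-8-(3-methylbutanoyloxy)-14-oxogermacra-1(10),11(13)-dien-12,6-olide with C2 and C9 cis on C1=C10 | C=C1C(=O)O[C@H]2[C@H]1[C@H](OC(=O)CC(C)C)C/C(C=O)=C\CC[C@@]1(C)O[C@@H]21 | target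

**Totals and risks**

Total step count: 18. Longest linear sequence: 16 steps (nerol 1 to 26 through steps 1, 2 and 5–18; steps 3 and 4 make the boronate 8).

The three steps most likely to fail:

Step 14. Ring closure may lose to intermolecular addition even at high dilution, or the addition may run through the chair with C2 equatorial, which would give the ring-trans olefin and the C8 epimer. The fallback makes C8–C9 between two molecules and closes the ring at C1=C10 instead, with known reactions only. From aldehyde 12, methylenation (Ph3P=CH2, THF, −78 °C) gives the terminal alkene F1. HF·pyridine frees the primary alcohol F2, and Dess–Martin periodinane gives the aldehyde F3. Methallylation with the antipode of B-methallyldiisopinocampheylborane that attacks the required face (Et2O, −78 °C, ethanolamine work-up) sets C8 and gives the homoallylic alcohol F4. Acylation with 3-methylbutanoic anhydride and DMAP gives the triene ester F5. Ring-closing metathesis between the C1 vinyl and C10 isopropenyl groups (second-generation Hoveyda–Grubbs catalyst, toluene, 0.001 M, 80 °C) closes the ten-membered ring with loss of ethylene; the ring-cis trisubstituted olefin is the less strained isomer. The route is rejoined at 24.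

Step 12. The chiral catalyst may discriminate the faces of this trisubstituted, 2-methyl-substituted olefin poorly, or may turn over slowly in the presence of the free hydroxyl and the selenide. The fallback gives up catalyst control at C1 and corrects C8 afterwards. From 17, borylation with achiral CuCl/Xantphos/KO-t-Bu and B2pin2 gives 18 together with its C1 epimer, the (1S)-boronate F6. The mixture is oxidised as in step 13 (19 and the epimeric aldehyde F7) and cyclised as in step 14. The (1S) series should pass through the mirror-related chair and give, via the borate F8, the ring-cis 8-epi alcohol F9, which is separated from 21 by chromatography. Mitsunobu esterification of F9 with 3-methylbutanoic acid (PPh3, DIAD, toluene) inverts C8 and gives 22, so both C1 epimers converge there.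

Step 5. The ester-deactivated boronate needs heat, at which the epoxy aldehyde may decompose, and Felkin–Anh face selectivity with an achiral reagent may be modest. The fallback sets C6 and C7 with a chiral reagent. From 3, the allenylzinc made from enantiopure 1-[(tert-butyldimethylsilyl)oxy]but-3-yn-2-yl methanesulfonate (Pd(OAc)2, PPh3, Et2Zn, THF, −20 °C; the mesylate antipode matched to the aldehyde) should give the anti homopropargylic alcohol F10. Palladium-catalysed cyclocarbonylation of this alkynol (PdI2, PBu3, CO, MeCN, 75 °C) introduces C12 and the exocyclic methylene and returns lactone 10.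

Further compounds
F1 | step 14 | terminal C1 alkene of the lactone silyl ether | C=C1C(=O)O[C@@H]([C@H]1CO[Si](C)(C)C(C)(C)C)[C@@H]1O[C@]1(C)CCC=C
F2 | step 14 | C8 primary alcohol of F1 | C=C1C(=O)O[C@@H]([C@H]1CO)[C@@H]1O[C@]1(C)CCC=C
F3 | step 14 | C8 aldehyde of F1 | C=C1C(=O)O[C@@H]([C@H]1C=O)[C@@H]1O[C@]1(C)CCC=C
F4 | step 14 | (8R)-homoallylic alcohol from methallylation of F3 | C=C1C(=O)O[C@@H]([C@H]1[C@H](O)CC(C)=C)[C@@H]1O[C@]1(C)CCC=C
F5 | step 14 | 8-O-(3-methylbutanoyl) ester of F4 | C=C1C(=O)O[C@@H]([C@H]1[C@H](OC(=O)CC(C)C)CC(C)=C)[C@@H]1O[C@]1(C)CCC=C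
F6 | step 12 | (1S)-epimer of boronate 18 | c1ccccc1[Se]C[C@@H]1C(=O)O[C@@H]([C@H]1CO)[C@@H]1O[C@]1(C)CC[C@H](B2OC(C)(C)C(C)(C)O2)C(C)=C
F7 | step 12 | (1S)-epimer of aldehyde 19 | c1ccccc1[Se]C[C@@H]1C(=O)O[C@@H]([C@H]1C=O)[C@@H]1O[C@]1(C)CC[C@H](B2OC(C)(C)C(C)(C)O2)C(C)=C
F8 | step 12 | 8-epimer of macrocyclic borate 20 | c1ccccc1[Se]C[C@@H]1C(=O)O[C@H]2[C@H]1[C@@H](OB3OC(C)(C)C(C)(C)O3)C/C(C)=C\CC[C@@]1(C)O[C@@H]21
F9 | step 12 | 8-epimer of macrocyclic alcohol 21 | c1ccccc1[Se]C[C@@H]1C(=O)O[C@H]2[C@H]1[C@@H](O)C/C(C)=C\CC[C@@]1(C)O[C@@H]21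
F10 | step 5 | anti homopropargylic alcohol (C6 OH, C7 CH2OTBS, terminal alkyne as C11≡C13) | C#C[C@H](CO[Si](C)(C)C(C)(C)C)[C@H](O)[C@@H]1O[C@]1(C)CCC=C(C)C
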